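**Retrosynthetic overview**

1. Numbering follows the target: ring A = C1–C6 (C1 carries the chain C1'–C8'), ring B = C4-C5-C7-C12, ring C = C7-C8-C11-C12, ring D = C8-C9-C10-C11. The strategy rests on ring A being joined to the cyclobutane ladder only through the C4–C5 bond: a C4=C5 double bond in the meso C8 ladder (rings B, C, D) is strained, open on one face only (ring C covers the other), and has enantiotopic carbons.
2. Target ⇒ isopropylidene acetal ⇒ C1'–C2' bond: copper-catalysed coupling of the C1' tosylate with a seven-carbon Grignard reagent carrying the protected 2-glyceryl ether. C1 comes from convex-face hydrogenation of a ring A dienoate.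
3. Ring A dienoate ⇒ meso ladderene + methyl coumalate: inverse-demand [4+2] addition across C4=C5 (bonds C3–C4 and C5–C6) with loss of CO2, made enantioselective by a chiral boron Lewis acid.
4. Ladderene ⇒ anti C8H8 ladder diene (mono-reduction) ⇒ two molecules of cis-3,4-dichlorocyclobutene (reductive dimerisation).
5. Ring order: rings B and D are the cyclobutene rings of the two molecules of starting material, ring C closes in their coupling, ring A is made last, in the key step.

Key step: step 3

Assumption: the sense of induction of the (S)-catalyst with this new diene/dienophile pair cannot be read from precedent; it is taken to give the enantiomer drawn, and the (R)-catalyst would be used otherwise with nothing else changed.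

**Route**

Step 1
Reactants: 1 cis-3,4-dichlorocyclobutene (two molecules per molecule of 2)
Product: 2 anti-tricyclo[4.2.0.0(2,5)]octa-3,7-diene
Conditions: Li/Hg (about 0.5 wt% Li, at least 2 equiv Li per molecule of 1), Et2O, rt, Ar
Reagents that add atoms: second molecule of cis-3,4-dichlorocyclobutene (1), Cl[C@H]1C=C[C@H]1Cl
Why: Reductive dimerisation of the allylic dichloride by lithium amalgam (two C4H4Cl2 units give C8H8 with loss of four chlorides, formally the dimerisation of a cyclobutadiene equivalent) is the known entry to this ladder diene; each new ring fusion is cis, and the anti placement of the two cyclobutene rings on the central ring is the outcome specific to lithium (sodium amalgam leads to the syn dimer).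

Step 2
Reactants: 2 anti-tricyclo[4.2.0.0(2,5)]octa-3,7-diene
Product: 3 anti-tricyclo[4.2.0.0(2,5)]oct-3-ene (meso ladderene, C4=C5 in ring B)
Conditions: KO2CN=NCO2K (0.6 equiv), AcOH, MeOH, 0 °C to rt; AgNO3-impregnated silica, pentane
Reagents that add atoms: none
Why: Diimide reduction (concerted syn transfer of H2 to a strained cis alkene) with a deficit of reagent should leave 3 as the main reduced product, separable by argentation chromatography from unchanged 2 (recycled) and from the saturated ladder; no stereocentre changes.

Step 3
Reactants: 3 anti-tricyclo[4.2.0.0(2,5)]oct-3-ene; 4 methyl coumalate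
Product: 6 ladder-fused methyl cyclohexadienecarboxylate (ester on C1, C1=C6 and C2=C3, cis,anti,cis,anti,cis), via bridged lactone 5 (not isolated)
Conditions: 4 (1.0 equiv), 3 (1.5 equiv), (S)-3,3-diphenyl-1-(o-tolyl)tetrahydro-1H,3H-pyrrolo[1,2-c][1,3,2]oxazaborole (25 mol%) pre-mixed with AlBr3 (20 mol%), CH2Cl2, −78 to −40 °C; then Et3N, Pd(PPh3)4 (5 mol%), THF, −40 to 0 °C; cold filtration through silica, 6 used at once
Reagents that add atoms: none
Why: Proposed new method: the coumalate, its LUMO lowered by the boron Lewis acid on the ester carbonyl, should add to the bent, strained C4=C5 π bond of 3 in a concerted suprafacial inverse-demand [4+2] cycloaddition, the closest known types being thermal inverse-demand Diels-Alder reactions of 2-pyrones with strained cycloalkenes and chiral-Lewis-acid-controlled pyrone cycloadditions with vinyl ethers, while the catalytic desymmetrisation of a meso hydrocarbon alkene is the new element. Ring A closes in this event as a six-membered ring by two-bond [4π+2π] cycloaddition (C3–C4 and C5–C6), first as the bicyclo[2.2.2] lactone 5. C4 and C5 are set by the substrate: ring C blocks one face of the cyclobutene, so the diene adds on the face carrying H7 and H12, H4 and H5 are pushed toward ring C, and the cis,anti,cis ladder results. The absolute sense (ester carbon on C1, not C2) depends on which enantiotopic alkene carbon bonds to the pyrone C6, and it needs the catalyst to shield one pyrone face while the bulky catalyst-bound ester bridge stays away from ring B and its H7/H12. CO2 is then removed without heating, because thermal retro-[4+2] loss from pyrone adducts of unactivated alkenes is expected to need about 100 °C, where the bicyclo[4.2.0]octadiene of 6 would open electrocyclically to a cyclooctatriene: 5 is an allylic carboxylate of the Morita-Baylis-Hillman type (C6–O next to the C1=C2 acrylate), so zerovalent palladium should ionise C6–O with inversion and the carboxylate left on C3 should depart as CO2 in an anti 1,4-elimination (the known palladium-catalysed decarboxylative elimination of allylic esters to 1,3-dienes), giving the C6=C1–C2=C3 dienoate at 0 °C.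

Step 4
Reactants: 6 ladder-fused methyl cyclohexadienecarboxylate
Product: 7 ladder-fused methyl cyclohexanecarboxylate (CO2Me on C1 cis to the C5–C7 and C4–C12 bonds; H1, H4, H5 on one face of ring A)
Conditions: H2 (1 atm), 5% Pd/C, EtOAc, 0 °C to rt
Reagents that add atoms: none
Why: Heterogeneous catalytic hydrogenation should first saturate the disubstituted C2=C3 bond (which also removes the diene needed for electrocyclic opening) and then add H2 to C1=C6 from the convex face of ring A, the face that carries H4 and H5 and is turned away from ring B, so that H1 ends cis to H4 and H5.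

Step 5
Reactants: 7 ladder-fused methyl cyclohexanecarboxylate
Product: 8 primary alcohol (C1'H2OH on C1)
Conditions: LiAlH4, THF, 0 °C
Reagents that add atoms: none
Why: Hydride reduction of the ester to the primary alcohol is fast at 0 °C and leaves C1 and the saturated ladder untouched.

Step 6
Reactants: 8 primary alcohol
Product: 9 C1' p-toluenesulfonate
Conditions: TsCl, Et3N, DMAP (cat.), CH2Cl2, 0 °C to rt
Reagents that add atoms: p-toluenesulfonyl chloride (TsCl), Cc1ccc(cc1)S(Cl)(=O)=O
Why: Sulfonylation of an unhindered primary alcohol turns C1' into an electrophile without touching any stereocentre.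

Step 7
Reactants: 10 2,2-dimethyl-1,3-dioxan-5-ol; 11 1,7-dibromoheptane
Product: 12 5-[(7-bromoheptyl)oxy]-2,2-dimethyl-1,3-dioxane
Conditions: NaH, DMF, 0 °C; then 11 (4 equiv), rt
Reagents that add atoms: none
Why: Williamson ether synthesis, the secondary alkoxide displacing one primary bromide by SN2 while the excess of 11 suppresses the double ether.

Step 8
Reactants: 9 C1' p-toluenesulfonate; 12 5-[(7-bromoheptyl)oxy]-2,2-dimethyl-1,3-dioxane
Product: 14 isopropylidene acetal of the target (C1'–C8' chain complete), via Grignard reagent 13 (not isolated)
Conditions: 12 (2 equiv), Mg, THF, 45 °C; then 9, Li2CuCl4 (5 mol%), THF, −40 °C to rt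
Reagents that add atoms: none
Why: Copper-catalysed sp3–sp3 cross-coupling of a primary alkyl Grignard reagent with a primary tosylate forms C1'–C2' by displacement at C1' and never passes through an epimerisable α-branched aldehyde, so C1 is not at risk.

Step 9
Reactants: 14 isopropylidene acetal of the target
Product: 15 2-{[8-(ladder-fused cyclohexyl)octyl]oxy}propane-1,3-diol (CNP0193334.1)
Conditions: AcOH/H2O/THF (4:1:1), 40 °C
Reagents that add atoms: none
Why: Acid-catalysed hydrolysis of the isopropylidene acetal frees the 1,3-diol, and the ether, the saturated ladder and all stereocentres are inert to dilute acid.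

**Compound list**

1 | cis-3,4-dichlorocyclobutene | Cl[C@H]1C=C[C@H]1Cl | starting material
2 | anti-tricyclo[4.2.0.0(2,5)]octa-3,7-diene | C1=C[C@H]2[C@@H]3C=C[C@@H]3[C@@H]12 | intermediate
3 | anti-tricyclo[4.2.0.0(2,5)]oct-3-ene (meso ladderene) | C1=C[C@H]2[C@@H]3CC[C@@H]3[C@@H]12 | intermediate
4 | methyl coumalate (methyl 2-oxo-2H-pyran-5-carboxylate) | COC(=O)C1=COC(=O)C=C1 | starting material
5 | bridged lactone: C3 and C6 linked by C(=O)–O (carbonyl on C3, O on C6), by C2=C1(CO2Me) and by C4–C5 of the ladder; lactone bridge on the side of ring B, ladder cis,anti,cis | COC(=O)C1=C[C@H]2C(=O)O[C@@H]1[C@H]1[C@@H]2[C@@H]2[C@H]3CC[C@H]3[C@H]12 | intermediate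
6 | ladder-fused methyl cyclohexadienecarboxylate (ester on C1, C1=C6 and C2=C3; H4/H5 cis, rings A/C anti across ring B, rings B/D anti across ring C) | COC(=O)C=1C=C[C@@H]2[C@H](C=1)[C@H]1[C@@H]3CC[C@@H]3[C@@H]21 | intermediate
7 | ladder-fused methyl cyclohexanecarboxylate (CO2Me on C1 cis to the C5–C7 and C4–C12 bonds) | COC(=O)[C@H]1CC[C@@H]2[C@H](C1)[C@H]1[C@@H]3CC[C@@H]3[C@@H]21 | intermediate
8 | primary alcohol (C1'H2OH on C1, configuration as in 7) | OC[C@H]1CC[C@@H]2[C@H](C1)[C@H]1[C@@H]3CC[C@@H]3[C@@H]21 | intermediate
9 | p-toluenesulfonate of 8 | Cc1ccc(cc1)S(=O)(=O)OC[C@H]1CC[C@@H]2[C@H](C1)[C@H]1[C@@H]3CC[C@@H]3[C@@H]21 | intermediate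
10 | 2,2-dimethyl-1,3-dioxan-5-ol | CC1(C)OCC(O)CO1 | starting material
11 | 1,7-dibromoheptane | BrCCCCCCCBr | starting material
12 | 5-[(7-bromoheptyl)oxy]-2,2-dimethyl-1,3-dioxane | CC1(C)OCC(CO1)OCCCCCCCBr | intermediate
13 | {7-[(2,2-dimethyl-1,3-dioxan-5-yl)oxy]heptyl}magnesium bromide | CC1(C)OCC(CO1)OCCCCCCC[Mg]Br | intermediate
14 | 2,2-dimethyl-5-{[8-(ladder-fused cyclohexyl)octyl]oxy}-1,3-dioxane (isopropylidene acetal of the target) | CC1(C)OCC(CO1)OCCCCCCCC[C@H]1CC[C@@H]2[C@H](C1)[C@H]1[C@@H]3CC[C@@H]3[C@@H]21 | intermediate
15 | 2-{[8-(ladder-fused cyclohexyl)octyl]oxy}propane-1,3-diol (CNP0193334.1) | OCC(CO)OCCCCCCCC[C@H]1CC[C@@H]2[C@H](C1)[C@H]1[C@@H]3CC[C@@H]3[C@@H]21 | target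

**Step count**

Total steps: 9. Longest linear sequence: 8 (steps 1 to 6, 8 and 9); step 7 is the one-step side branch.

**Steps most likely to fail**

Step 3. The catalyst may not turn over because the carbonyl-rich products hold the Lewis acid, the strong Lewis acid may trigger cationic rearrangement or oligomerisation of the strained alkene, facial discrimination may be poor because the catalyst can bind either carbonyl of the pyrone, or the diene may be lost by electrocyclic opening. The fallback uses known chemistry only, never forms the fragile dienoate, and sets out from 3 and 4. They are heated without catalyst (toluene, 80 to 90 °C, sealed vessel), a thermal inverse-demand Diels-Alder reaction that should stop at the racemic bridged lactone F1 because CO2 loss needs a higher temperature. Hydrogenation (H2, Pd/C) saturates its C1=C2 bond to give the racemic saturated lactone F2. DBU (THF, rt) opens this β-acyloxy ester by E1cB elimination to the racemic enoate acid F3 (C1=C6, CO2H on C3). Photocatalytic hydrodecarboxylation (9-mesityl-10-methylacridinium tetrafluoroborate, diphenyl disulfide, N,N-diisopropylethylamine, 2,2,2-trifluoroethanol, blue light) removes the C3 carboxyl and gives the racemic enoate F4. Both orientations of the lactone bridge converge at this point. Convex-face hydrogenation as in step 4 gives the racemic saturated ester F5, which is resolved by preparative chromatography on a chiral stationary phase. The fallback comes back to the route at 7.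

Step 4. Facial selectivity at C1 may be poor, the double bond may migrate on the metal surface, a strained ring bond may be hydrogenolysed, or the diene may open before it is reduced. The fallback sets out from 6 and reduces the two double bonds separately without a hydrogenation catalyst. Diimide (KO2CN=NCO2K, AcOH, MeOH, 0 °C) should reduce only the disubstituted, non-ester-bearing C2=C3 bond and give the enoate F6. Conjugate reduction with [(Ph3P)CuH]6 and PhSiH3 (toluene, rt), followed by protonation of the ester enolate from the convex face of ring A on aqueous work-up, then sets C1 in the same sense. The fallback comes back to the route at 7; any C1 epimer would be removed by chromatography at the stage of alcohol 8.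

Step 2. Under- and over-reduction are statistically unavoidable, and the volatile C8 hydrocarbons may be lost during separation. The fallback sets out from 2 and moves the saturation of ring D behind the ring A annulation. Diene 2, in excess, is taken directly into the conditions of step 3; its two double bonds are equivalent (related by the twofold axis) and each has the same open face. The same bonds should form via the ring D-unsaturated bridged lactone F7 to give the ring D-unsaturated dienoate F8. The hydrogenation of step 4, now with three equivalents of H2, reduces the ring D cyclobutene together with the diene, and the fallback comes back to the route at 7.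

**Further compounds**

F1 | step 3 | racemic bridged lactone (one enantiomer drawn; lactone bridge syn to ring B shown, the anti isomer may accompany it) | COC(=O)C1=C[C@H]2C(=O)O[C@@H]1[C@H]1[C@@H]2[C@@H]2[C@H]3CC[C@H]3[C@H]12
F2 | step 3 | racemic saturated bridged lactone (C1 epimers, one enantiomer drawn) | COC(=O)C1C[C@H]2C(=O)O[C@@H]1[C@H]1[C@@H]2[C@@H]2[C@H]3CC[C@H]3[C@H]12
F3 | step 3 | racemic enoate acid (C1=C6, CO2H on C3 cis to the C4–C12 bond, one enantiomer drawn) | COC(=O)C=1C[C@@H](C(O)=O)[C@@H]2[C@H](C=1)[C@H]1[C@@H]3CC[C@@H]3[C@@H]21
F4 | step 3 | racemic ladder-fused methyl cyclohex-1-enecarboxylate (C1=C6, one enantiomer drawn) | COC(=O)C=1CC[C@@H]2[C@H](C=1)[C@H]1[C@@H]3CC[C@@H]3[C@@H]21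
F5 | step 3 | racemic ladder-fused methyl cyclohexanecarboxylate (racemate of 7, one enantiomer drawn) | COC(=O)[C@H]1CC[C@@H]2[C@H](C1)[C@H]1[C@@H]3CC[C@@H]3[C@@H]21
F6 | step 4 | ladder-fused methyl cyclohex-1-enecarboxylate (C1=C6, single enantiomer) | COC(=O)C=1CC[C@@H]2[C@H](C=1)[C@H]1[C@@H]3CC[C@@H]3[C@@H]21
F7 | step 2 | ring D-unsaturated bridged lactone (C9=C10 retained) | COC(=O)C1=C[C@H]2C(=O)O[C@@H]1[C@H]1[C@@H]2[C@@H]2[C@H]3C=C[C@H]3[C@H]12
F8 | step 2 | ring D-unsaturated dienoate (C1=C6, C2=C3 and C9=C10) | COC(=O)C=1C=C[C@@H]2[C@H](C=1)[C@H]1[C@@H]3C=C[C@@H]3[C@@H]21
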